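Millimolar of catalyst, not minutes, was the unit I reckoned this flask in. The beta flask is the flask asked about, followed so far up to 50.0 min; the theta flask differed from it by twice the starting material.

| flask | starting material | gas phase | catalyst | remark | time |
|---|---|---|---|---|---|
| beta | 0.23 M | 120 mM (held) | 0.23 mM | the very flask that is asked about, followed so far |  |
| theta | 0.46 M | 120 mM (held) | 0.23 mM | run made earlier |  |
| flask | 0.23 M | 120 mM (held) | 0.23 mM |  | 4.0 h |

- beta (time / min: target / %): 10.0: 11; 20.0: 33; 30.0: 40; 40.0: 58; 50.0: 68
- theta (time / h: target / %): 0.333: 23; 0.667: 42; 1.00: 59; 2.00: 81; 4.00: 84

(standard deviation of a reading: 2 percentage points)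

1. the target standing at 4.0 h, as a percentage of the starting material charged
2. the change that raises the amount of target at 4.0 h, in percent of the starting material charged most ("none" if none brings more than 2 percentage points) (summer / winter / dawn / none)
3. amount of target at 4.0 h, in percent of the starting material charged, after dawn

- summer: doubling the amount of catalyst, all else as stated
- winter: doubling the transfer coefficient of the gas phase, all else as stated
- dawn: doubling the saturation concentration of gas phase, all else as stated

The theta flask flattened, rising 3 percentage points between 2.00 h and 4.00 h against a scatter of 2 points. I read that plateau as spent starting material. The ways to target and to uncatalysed product each take one starting material and one dissolved gas, so both concentrations cancel from the ratio of their rates and [catalyst] stays. Beta and theta, with equal [catalyst], should therefore end on one split, whatever their speeds.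

From the theta plateau I read 0.0438 mM, the even-split catalyst concentration, at which the two ways run equally fast. [catalyst] divided by it is the selectivity factor, and the target's share is [catalyst]/([catalyst] + even-split concentration). For the beta flask that gave 84.0%. Beta still lacked 19.0% of that ceiling at 50.0 min, which, counted crudely, meant a half-life of 20.9 min, and 4.0 h holds about 11.5 of them. More gas could then add nothing that I could reckon, while I reckoned summer, which doubles the catalyst, at 91.3%, a gain of 7.3 points, more than the margin of 2 points.

The forecast said 84%, summer as the best change, and 84% after dawn: “More gas (winter, dawn) only speeds up a finished reaction”.

    2 dissolved gas → self-condensation product (k = 0.800 /M/min)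
    gas phase ⇌ dissolved gas, rate k2*(csat - [dissolved gas]) (kL = 0.0600 /min)
    starting material + dissolved gas → uncatalysed product (k = 0.200 /M/min)
    starting material + dissolved gas + catalyst → catalyst + target (k = 4300 /M²/min)

The beta flask gave 83.2%, and 83.2% after dawn, with summer the best change at 7.6 points. It held 0% starting material at 4.00 h, and target already stood at 82.8% after 2.00 h. The even-split concentration had put the gain from summer at 7.3 points. On the neighbour flask with 5.8 × 10⁻⁵ M catalyst, it gives 57.0% target; the computed flask gave 55.1%, beside 44.2% uncatalysed product.

The readings were generated by integration from invented constants; scatter was added.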